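**Plan**

1. Cuts: the C3 methyl is traced back to an ester and then to a geminal diester. The tetrahydrofuran is then cut at O1–C5 and C2–C3, giving an aryl cyclopropane-1,1-diester (C3, C4, C5) and a benzaldehyde (C2, O1). The aldehyde is cut at the ring A–alkenyl bond and at the C–B bond of an aryl propyne adduct.
2. Enabling feature: the ring O1/C2/C3/C4/C5 has its two aryl groups cis on C2 and C5 either side of O1, with the C4 methyl trans to the C5 aryl. This is the pattern left when an aldehyde C=O inserts into the donor–acceptor bond of a cis-2-methyl-3-arylcyclopropane-1,1-diester (C5 = donor carbon, C4 = its methyl neighbour, C3 = malonate carbon).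
3. Forward order: cyclopropane 8 (steps 1–4) and aldehyde 18 (steps 5–10) are made separately. Step 11 joins them and closes the only heterocycle. Steps 12–17 turn C3(CO2Me)2 into C3–CH3 and free the phenols.
4. Stereochemistry: C4 comes from Cu-catalysed asymmetric cyclopropanation of a Z-alkene. C5 comes from inversion of the cyclopropane aryl carbon and C2 from cis-selective closure, both in step 11. C3 comes from thermodynamic equilibration of the ester (step 13). The side-chain centre comes from Ir-catalysed asymmetric hydrogenation (step 9).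
5. Protecting groups: pivalate on the donor ring (keeps it a weak donor), benzyl ethers on the aldehyde rings (inert to chloride at 150 °C and to methoxide); they are removed in steps 13 and 17.

Key step: step 11

Remarks on the chemistry:
- Ring numbering used throughout is O1, C2 (bears ring A, the trisubstituted aryl), C3, C4, C5 (bears the 4-hydroxyphenyl group). With it the target is (2R,3R,4S,5S) with an (R) side chain.
- Assumption: the sense of induction of the chiral Cu and Ir catalysts is taken from the parent cis-β-methylstyrene and (E)-α-methylstilbene. The ligand antipode is chosen to give (2R,3R)-8 and (R)-16, to be confirmed on these compounds.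

**Route**

Step 1
Reactants: 1 4-hydroxybenzaldehyde
Product: 2 4-formylphenyl pivalate
Conditions: PivCl, Et3N, DMAP (cat.), CH2Cl2, 0 °C → rt
Reagents that add atoms: pivaloyl chloride, CC(C)(C)C(=O)Cl
Why: DMAP-catalysed acylation of the phenol; the hindered pivalate should survive the ylide of step 2 and makes the aryl ring only a weak donor for steps 4 and 11.

Step 2
Reactants: 2 4-formylphenyl pivalate; 3 ethyltriphenylphosphonium bromide
Product: 5 (Z)-4-(prop-1-en-1-yl)phenyl pivalate, via ethylidenetriphenylphosphorane 4 (not isolated)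
Conditions: 3, NaHMDS, THF, 0 °C; then 2, −78 °C → rt
Reagents that add atoms: none
Why: Wittig reaction of a salt-free non-stabilised ylide under kinetic control should give mainly the Z-alkene through the cis-oxaphosphetane; the aldehyde reacts far faster than the hindered aryl ester, and residual E isomer is removed on AgNO3-doped silica before step 4.

Step 3
Reactants: 6 dimethyl malonate
Product: 7 phenyliodonium bis(methoxycarbonyl)methanide
Conditions: PhI(OAc)2, KOH, MeCN, 0 °C
Reagents that add atoms: (diacetoxyiodo)benzene, CC(=O)OI(OC(C)=O)c1ccccc1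
Why: Base-mediated condensation of the malonate with the iodine(III) diacetate gives the iodonium ylide, a storable carbene source that avoids a diazo compound.

Step 4
Reactants: 5 (Z)-4-(prop-1-en-1-yl)phenyl pivalate; 7 phenyliodonium bis(methoxycarbonyl)methanide
Product: 8 dimethyl (2R,3R)-2-methyl-3-[4-(pivaloyloxy)phenyl]cyclopropane-1,1-dicarboxylate (methyl and aryl cis)
Conditions: Cu(MeCN)4PF6 (10 mol%), chiral side-arm bisoxazoline ligand (12 mol%), 4 Å MS, toluene, 0 °C → rt
Reagents that add atoms: none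
Why: Copper(I)–bisoxazoline-catalysed asymmetric cyclopropanation of a cis-1,2-disubstituted aryl alkene with a malonate iodonium ylide; the concerted carbene transfer is stereospecific, so the Z-alkene gives the cis-cyclopropane, and the ligand selects the alkene face and so sets C2 and C3 as (2R,3R).

Step 5
Reactants: 9 1-(benzyloxy)-4-iodobenzene; 10 propyne
Product: 11 1-(benzyloxy)-4-(prop-1-yn-1-yl)benzene
Conditions: propyne (1 atm), PdCl2(PPh3)2 (2 mol%), CuI (4 mol%), Et3N, THF, rt
Reagents that add atoms: none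
Why: Sonogashira coupling of an aryl iodide with a terminal alkyne proceeds at room temperature and leaves the benzyl ether untouched.

Step 6
Reactants: 11 1-(benzyloxy)-4-(prop-1-yn-1-yl)benzene
Product: 12 (Z)-2-{1-[4-(benzyloxy)phenyl]prop-1-en-2-yl}-4,4,5,5-tetramethyl-1,3,2-dioxaborolane
Conditions: B2pin2, CuCl (5 mol%), P(p-tol)3 (6 mol%), NaOtBu (10 mol%), MeOH (2 equiv), THF, rt
Reagents that add atoms: bis(pinacolato)diboron, CC1(C)OB(OC1(C)C)B1OC(C)(C)C(C)(C)O1
Why: Copper-catalysed formal hydroboration of an aryl alkyl alkyne (syn-borylcupration, then protonation) places boron on the carbon remote from the aryl ring with H and B cis, which fixes the alkene geometry that step 8 transfers to the stilbene.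

Step 7
Reactants: 13 4-bromo-2-iodophenol
Product: 14 1-(benzyloxy)-4-bromo-2-iodobenzene
Conditions: BnBr, K2CO3, DMF, rt
Reagents that add atoms: benzyl bromide, BrCc1ccccc1
Why: Williamson ether synthesis on the phenoxide; benzyl is chosen because it withstands steps 8–16 and leaves by neutral hydrogenolysis at the end.

Step 8
Reactants: 12 (Z)-2-{1-[4-(benzyloxy)phenyl]prop-1-en-2-yl}-4,4,5,5-tetramethyl-1,3,2-dioxaborolane; 14 1-(benzyloxy)-4-bromo-2-iodobenzene
Product: 15 (E)-1-(benzyloxy)-2-{1-[4-(benzyloxy)phenyl]prop-1-en-2-yl}-4-bromobenzene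
Conditions: Pd(dppf)Cl2 (3 mol%), K3PO4, 1,4-dioxane/H2O, 60 °C
Reagents that add atoms: none
Why: Suzuki–Miyaura coupling occurs with retention at the alkenyl boronate and at C–I in preference to C–Br (faster oxidative addition), so the E trisubstituted stilbene should form with the bromide kept for step 10.

Step 9
Reactants: 15 (E)-1-(benzyloxy)-2-{1-[4-(benzyloxy)phenyl]prop-1-en-2-yl}-4-bromobenzene
Product: 16 1-(benzyloxy)-2-{(2R)-1-[4-(benzyloxy)phenyl]propan-2-yl}-4-bromobenzene
Conditions: H2 (50 bar), [Ir(cod)(tBu-PHOX-type P,N ligand)]BArF (1–2 mol%), CH2Cl2, rt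
Reagents that add atoms: none
Why: Iridium–phosphinooxazoline-catalysed asymmetric hydrogenation of an unfunctionalised trisubstituted alkene, for which (E)-α-methylstilbenes are the standard substrates; the catalyst differentiates the alkene faces and sets the side-chain centre as R, and the aryl bromide and benzyl ethers are inert to it.

Step 10
Reactants: 16 1-(benzyloxy)-2-{(2R)-1-[4-(benzyloxy)phenyl]propan-2-yl}-4-bromobenzene
Product: 18 4-(benzyloxy)-3-{(2R)-1-[4-(benzyloxy)phenyl]propan-2-yl}benzaldehyde, via aryllithium 17 (not isolated)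
Conditions: n-BuLi, THF, −78 °C; then DMF, −78 → 0 °C; aq. NH4Cl
Reagents that add atoms: N,N-dimethylformamide, CN(C)C=O
Why: Bromine–lithium exchange at −78 °C is faster than any deprotonation, and formylation of the aryllithium with DMF gives the aldehyde after hydrolysis of the hemiaminal; the benzylic stereocentre is not acidic enough to be touched.

Step 11
Reactants: 8 dimethyl (2R,3R)-2-methyl-3-[4-(pivaloyloxy)phenyl]cyclopropane-1,1-dicarboxylate; 18 4-(benzyloxy)-3-{(2R)-1-[4-(benzyloxy)phenyl]propan-2-yl}benzaldehyde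
Product: 19 dimethyl (2S,4S,5S)-2-{4-(benzyloxy)-3-[(2R)-1-(4-(benzyloxy)phenyl)propan-2-yl]phenyl}-4-methyl-5-[4-(pivaloyloxy)phenyl]tetrahydrofuran-3,3-dicarboxylate (2,5-cis and 4,5-trans)
Conditions: 18 (1.3 equiv), Sn(OTf)2 (10 mol%), CH2Cl2, rt
Reagents that add atoms: none
Why: Tin(II) chelates the geminal diester of 8 and polarises the C1–C3 bond of the cyclopropane, the carbonyl oxygen of 18 attacks the aryl-bearing carbon from the rear in an SN2-like opening that releases ring strain and inverts that carbon (new O1–C5), and the tin malonate enolate then adds to the (E)-oxocarbenium carbon (new C2–C3). The closest known reaction type is the Lewis-acid-catalysed (3+2) annulation of aryl cyclopropane-1,1-diesters, 2,3-disubstituted ones included, with aldehydes to give 2,5-cis-tetrahydrofurans. The one ring closes in an aldol-type 5-(enolexo)-endo-trig step, which oxocarbenium electrophiles undergo readily. C5 is controlled by the cyclopropane configuration through inversion, so the cis aryl/methyl pair of 8 becomes the 4,5-trans pair while C4 is carried over untouched; C2 is controlled by an envelope transition state with both aryl groups and the C4 methyl pseudo-equatorial, which puts the C2 and C5 aryl groups cis. The step needs stereospecific opening instead of ionisation, and cleavage of the bond to the aryl carbon and not to the methyl carbon: the weakly donating pivaloyloxyphenyl group disfavours a free benzylic cation, the electron-rich aldehyde is a good oxygen nucleophile, and only the aryl-bearing carbon is benzylic.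

Step 12
Reactants: 19 dimethyl (2S,4S,5S)-2-{4-(benzyloxy)-3-[(2R)-1-(4-(benzyloxy)phenyl)propan-2-yl]phenyl}-4-methyl-5-[4-(pivaloyloxy)phenyl]tetrahydrofuran-3,3-dicarboxylate
Product: 20 methyl (2R,3RS,4S,5S)-2-{4-(benzyloxy)-3-[(2R)-1-(4-(benzyloxy)phenyl)propan-2-yl]phenyl}-4-methyl-5-[4-(pivaloyloxy)phenyl]tetrahydrofuran-3-carboxylate (C3 epimers; taken on crude)
Conditions: LiCl, H2O, DMSO, 150 °C
Reagents that add atoms: none
Why: Krapcho dealkoxycarbonylation: chloride demethylates one ester, the carboxylate loses CO2 and water protonates the ester enolate; benzyl ethers are inert, the C3 mixture is corrected in step 13, any phenol from partial loss of the pivalate converges there too, and the change of the C2 descriptor from S to R is a priority effect only.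

Step 13
Reactants: 20 methyl (2R,3RS,4S,5S)-2-{4-(benzyloxy)-3-[(2R)-1-(4-(benzyloxy)phenyl)propan-2-yl]phenyl}-4-methyl-5-[4-(pivaloyloxy)phenyl]tetrahydrofuran-3-carboxylate
Product: 21 methyl (2R,3R,4S,5S)-2-{4-(benzyloxy)-3-[(2R)-1-(4-(benzyloxy)phenyl)propan-2-yl]phenyl}-5-(4-hydroxyphenyl)-4-methyltetrahydrofuran-3-carboxylate
Conditions: NaOMe, MeOH/THF, rt; aq. NH4Cl
Reagents that add atoms: none
Why: Methoxide removes the pivalate by transesterification and epimerises C3 through the ester enolate (thermodynamic equilibration); the ester should settle trans to the larger C2 aryl group and cis to the C4 methyl, which is the C3 configuration of the target, and methoxide in methanol leaves the methyl ester as it is.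

Step 14
Reactants: 21 methyl (2R,3R,4S,5S)-2-{4-(benzyloxy)-3-[(2R)-1-(4-(benzyloxy)phenyl)propan-2-yl]phenyl}-5-(4-hydroxyphenyl)-4-methyltetrahydrofuran-3-carboxylate
Product: 22 [(2R,3S,4S,5S)-2-{4-(benzyloxy)-3-[(2R)-1-(4-(benzyloxy)phenyl)propan-2-yl]phenyl}-5-(4-hydroxyphenyl)-4-methyltetrahydrofuran-3-yl]methanol
Conditions: LiAlH4, THF, 0 °C
Reagents that add atoms: none
Why: Hydride reduction of the ester to the primary alcohol; the phenoxide, the benzyl ethers and the ring ether are inert, and no stereocentre is touched (the C3 descriptor changes by priority only).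

Step 15
Reactants: 22 [(2R,3S,4S,5S)-2-{4-(benzyloxy)-3-[(2R)-1-(4-(benzyloxy)phenyl)propan-2-yl]phenyl}-5-(4-hydroxyphenyl)-4-methyltetrahydrofuran-3-yl]methanol
Product: 23 4-[(2S,3S,4R,5R)-5-{4-(benzyloxy)-3-[(2R)-1-(4-(benzyloxy)phenyl)propan-2-yl]phenyl}-4-(iodomethyl)-3-methyltetrahydrofuran-2-yl]phenol (in the route numbering 2R,3R,4S,5S)
Conditions: PPh3, I2, imidazole, CH2Cl2, 0 °C → rt
Reagents that add atoms: iodine, II
Why: Appel reaction: the preformed phosphonium iodide activates only the aliphatic alcohol, which iodide displaces at the primary carbon, while the phenol cannot undergo substitution and is returned on work-up.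

Step 16
Reactants: 23 4-[(2S,3S,4R,5R)-5-{4-(benzyloxy)-3-[(2R)-1-(4-(benzyloxy)phenyl)propan-2-yl]phenyl}-4-(iodomethyl)-3-methyltetrahydrofuran-2-yl]phenol
Product: 24 4-[(2S,3S,4R,5R)-5-{4-(benzyloxy)-3-[(2R)-1-(4-(benzyloxy)phenyl)propan-2-yl]phenyl}-3,4-dimethyltetrahydrofuran-2-yl]phenol (in the route numbering 2R,3R,4S,5S)
Conditions: LiEt3BH, THF, 0 °C → rt
Reagents that add atoms: none
Why: SN2 displacement of the primary iodide by the strongly nucleophilic hydride donor turns CH2I into the C3 methyl group without touching a stereocentre; one further equivalent is consumed by the phenol, and benzyl ethers are stable.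

Step 17
Reactants: 24 4-[(2S,3S,4R,5R)-5-{4-(benzyloxy)-3-[(2R)-1-(4-(benzyloxy)phenyl)propan-2-yl]phenyl}-3,4-dimethyltetrahydrofuran-2-yl]phenol
Product: 25 (2R,3R,4S,5S)-2-{4-hydroxy-3-[(2R)-1-(4-hydroxyphenyl)propan-2-yl]phenyl}-5-(4-hydroxyphenyl)-3,4-dimethyltetrahydrofuran (target)
Conditions: H2 (1 atm), 10% Pd/C, EtOAc/MeOH, rt
Reagents that add atoms: none
Why: Hydrogenolysis of the two aryl benzyl ethers over Pd/C under neutral conditions at 1 atm should be much faster than cleavage of the benzylic C–O bonds of the tetrahydrofuran, so the reaction is stopped once the benzyl groups are gone.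

**Compound list**

1 | 4-hydroxybenzaldehyde | O=Cc1ccc(O)cc1 | starting material
2 | 4-formylphenyl pivalate | CC(C)(C)C(=O)Oc1ccc(C=O)cc1 | intermediate
3 | ethyltriphenylphosphonium bromide | CC[P+](c1ccccc1)(c1ccccc1)c1ccccc1.[Br-] | starting material
4 | ethylidenetriphenylphosphorane | CC=P(c1ccccc1)(c1ccccc1)c1ccccc1 | intermediate (not isolated)
5 | (Z)-4-(prop-1-en-1-yl)phenyl pivalate | C/C=C\c1ccc(OC(=O)C(C)(C)C)cc1 | intermediate
6 | dimethyl malonate | COC(=O)CC(=O)OC | starting material
7 | phenyliodonium bis(methoxycarbonyl)methanide | COC(=O)[C-](C(=O)OC)[I+]c1ccccc1 | intermediate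
8 | dimethyl (2R,3R)-2-methyl-3-[4-(pivaloyloxy)phenyl]cyclopropane-1,1-dicarboxylate (cis) | COC(=O)C1(C(=O)OC)[C@H](C)[C@@H]1c1ccc(OC(=O)C(C)(C)C)cc1 | intermediate
9 | 1-(benzyloxy)-4-iodobenzene | Ic1ccc(OCc2ccccc2)cc1 | starting material
10 | propyne | CC#C | starting material
11 | 1-(benzyloxy)-4-(prop-1-yn-1-yl)benzene | CC#Cc1ccc(OCc2ccccc2)cc1 | intermediate
12 | (Z)-2-{1-[4-(benzyloxy)phenyl]prop-1-en-2-yl}-4,4,5,5-tetramethyl-1,3,2-dioxaborolane | C/C(B1OC(C)(C)C(C)(C)O1)=C\c1ccc(OCc2ccccc2)cc1 | intermediate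
13 | 4-bromo-2-iodophenol | Oc1ccc(Br)cc1I | starting material
14 | 1-(benzyloxy)-4-bromo-2-iodobenzene | Brc1ccc(OCc2ccccc2)c(I)c1 | intermediate
15 | (E)-1-(benzyloxy)-2-{1-[4-(benzyloxy)phenyl]prop-1-en-2-yl}-4-bromobenzene | C/C(c1cc(Br)ccc1OCc1ccccc1)=C\c1ccc(OCc2ccccc2)cc1 | intermediate
16 | 1-(benzyloxy)-2-{(2R)-1-[4-(benzyloxy)phenyl]propan-2-yl}-4-bromobenzene | Brc1ccc(OCc2ccccc2)c([C@H](C)Cc2ccc(OCc3ccccc3)cc2)c1 | intermediate
17 | [4-(benzyloxy)-3-{(2R)-1-[4-(benzyloxy)phenyl]propan-2-yl}phenyl]lithium | [Li]c1ccc(OCc2ccccc2)c([C@H](C)Cc2ccc(OCc3ccccc3)cc2)c1 | intermediate (not isolated)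
18 | 4-(benzyloxy)-3-{(2R)-1-[4-(benzyloxy)phenyl]propan-2-yl}benzaldehyde | O=Cc1ccc(OCc2ccccc2)c([C@H](C)Cc2ccc(OCc3ccccc3)cc2)c1 | intermediate
19 | dimethyl (2S,4S,5S)-2-{4-(benzyloxy)-3-[(2R)-1-(4-(benzyloxy)phenyl)propan-2-yl]phenyl}-4-methyl-5-[4-(pivaloyloxy)phenyl]tetrahydrofuran-3,3-dicarboxylate | COC(=O)C1(C(=O)OC)[C@H](C)[C@@H](c2ccc(OC(=O)C(C)(C)C)cc2)O[C@H]1c1ccc(OCc2ccccc2)c([C@H](C)Cc2ccc(OCc3ccccc3)cc2)c1 | intermediate
20 | methyl (2R,3RS,4S,5S)-2-{4-(benzyloxy)-3-[(2R)-1-(4-(benzyloxy)phenyl)propan-2-yl]phenyl}-4-methyl-5-[4-(pivaloyloxy)phenyl]tetrahydrofuran-3-carboxylate (C3 epimers) | COC(=O)C1[C@H](C)[C@@H](c2ccc(OC(=O)C(C)(C)C)cc2)O[C@H]1c1ccc(OCc2ccccc2)c([C@H](C)Cc2ccc(OCc3ccccc3)cc2)c1 | intermediate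
21 | methyl (2R,3R,4S,5S)-2-{4-(benzyloxy)-3-[(2R)-1-(4-(benzyloxy)phenyl)propan-2-yl]phenyl}-5-(4-hydroxyphenyl)-4-methyltetrahydrofuran-3-carboxylate | COC(=O)[C@@H]1[C@H](C)[C@@H](c2ccc(O)cc2)O[C@H]1c1ccc(OCc2ccccc2)c([C@H](C)Cc2ccc(OCc3ccccc3)cc2)c1 | intermediate
22 | [(2R,3S,4S,5S)-2-{4-(benzyloxy)-3-[(2R)-1-(4-(benzyloxy)phenyl)propan-2-yl]phenyl}-5-(4-hydroxyphenyl)-4-methyltetrahydrofuran-3-yl]methanol | OC[C@@H]1[C@H](C)[C@@H](c2ccc(O)cc2)O[C@H]1c1ccc(OCc2ccccc2)c([C@H](C)Cc2ccc(OCc3ccccc3)cc2)c1 | intermediate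
23 | (2R,3R,4S,5S)-2-{4-(benzyloxy)-3-[(2R)-1-(4-(benzyloxy)phenyl)propan-2-yl]phenyl}-5-(4-hydroxyphenyl)-3-(iodomethyl)-4-methyltetrahydrofuran | IC[C@@H]1[C@H](C)[C@@H](c2ccc(O)cc2)O[C@H]1c1ccc(OCc2ccccc2)c([C@H](C)Cc2ccc(OCc3ccccc3)cc2)c1 | intermediate
24 | (2R,3R,4S,5S)-2-{4-(benzyloxy)-3-[(2R)-1-(4-(benzyloxy)phenyl)propan-2-yl]phenyl}-5-(4-hydroxyphenyl)-3,4-dimethyltetrahydrofuran | C[C@@H]1[C@H](C)[C@@H](c2ccc(O)cc2)O[C@H]1c1ccc(OCc2ccccc2)c([C@H](C)Cc2ccc(OCc3ccccc3)cc2)c1 | intermediate
25 | (2R,3R,4S,5S)-2-{4-hydroxy-3-[(2R)-1-(4-hydroxyphenyl)propan-2-yl]phenyl}-5-(4-hydroxyphenyl)-3,4-dimethyltetrahydrofuran | C[C@@H]1[C@H](C)[C@@H](c2ccc(O)cc2)O[C@H]1c1ccc(O)c([C@H](C)Cc2ccc(O)cc2)c1 | target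

**Step count and risks**

Total steps: 17. Longest linear sequence: 12 steps (steps 5, 6, 8–17, from 9).

Steps most likely to fail:

1. Step 11. The aldehyde is a weak nucleophile and the cis-cyclopropane is hindered, so opening may be slower than reversible ionisation of 8. That would isomerise 8 to the trans form or erode the configuration at the donor carbon, which shows up as loss of the 4,5-trans relationship. The fallback makes the same two bonds one at a time. It sets out from 18 and 8. Aldehyde 18 is reduced with NaBH4 in MeOH to {4-(benzyloxy)-3-[(2R)-1-(4-(benzyloxy)phenyl)propan-2-yl]phenyl}methanol F1. This alcohol, a far better nucleophile than the aldehyde, opens 8 under Lewis acid catalysis (Cu(OTf)2 or Sc(OTf)3, CH2Cl2) in an SN2-type reaction with inversion to give dimethyl 2-[(1S,2S)-1-({4-(benzyloxy)-3-[(2R)-1-(4-(benzyloxy)phenyl)propan-2-yl]benzyl}oxy)-1-[4-(pivaloyloxy)phenyl]propan-2-yl]malonate F2. Oxidation of its p-alkoxybenzyl ether C–H with DDQ (CH2Cl2, LiClO4, 2,6-dichloropyridine) generates the same oxocarbenium ion, which the malonate closes onto. The fallback comes back to the route at 19.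

2. Step 4. Facial selectivity of the carbene transfer to the Z-alkene may be insufficient, or cis geometry may be partly lost, giving 8 of low enantiomeric or diastereomeric purity. The fallback replaces catalyst control by resolution. It sets out from 6 and 5. Diazo transfer to 6 (p-acetamidobenzenesulfonyl azide, Et3N, MeCN) gives dimethyl 2-diazomalonate F3. Rh2(esp)2-catalysed, stereospecific cyclopropanation of 5 gives racemic dimethyl cis-2-methyl-3-[4-(pivaloyloxy)phenyl]cyclopropane-1,1-dicarboxylate F4. Preparative chromatography on a chiral stationary phase separates the enantiomers. The fallback comes back to the route at 8.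

3. Step 12. At 150 °C the ester enolate formed on decarboxylation may expel the ring oxygen from C2 (E1cB ring opening), which would scramble C2 or destroy the ring. The fallback avoids a free enolate at high temperature. It sets out from 19. LiOH in THF/MeOH/H2O at 50 °C hydrolyses one ester and the pivalate to give 2-{4-(benzyloxy)-3-[(2R)-1-(4-(benzyloxy)phenyl)propan-2-yl]phenyl}-5-(4-hydroxyphenyl)-3-(methoxycarbonyl)-4-methyltetrahydrofuran-3-carboxylic acid F5. Heating in toluene at about 100 °C decarboxylates this malonic half-acid through a neutral cyclic transition state to methyl 2-{4-(benzyloxy)-3-[(2R)-1-(4-(benzyloxy)phenyl)propan-2-yl]phenyl}-5-(4-hydroxyphenyl)-4-methyltetrahydrofuran-3-carboxylate as C3 epimers F6. Equilibration with NaOMe in MeOH as in step 13 follows. The fallback comes back to the route at 21.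

**Further compounds**

F1 | step 11 | {4-(benzyloxy)-3-[(2R)-1-(4-(benzyloxy)phenyl)propan-2-yl]phenyl}methanol | OCc1ccc(OCc2ccccc2)c([C@H](C)Cc2ccc(OCc3ccccc3)cc2)c1
F2 | step 11 | dimethyl 2-[(1S,2S)-1-({4-(benzyloxy)-3-[(2R)-1-(4-(benzyloxy)phenyl)propan-2-yl]benzyl}oxy)-1-[4-(pivaloyloxy)phenyl]propan-2-yl]malonate | COC(=O)C(C(=O)OC)[C@H](C)[C@@H](c1ccc(OC(=O)C(C)(C)C)cc1)OCc1ccc(OCc2ccccc2)c([C@H](C)Cc2ccc(OCc3ccccc3)cc2)c1
F3 | step 4 | dimethyl 2-diazomalonate | COC(=O)C(=[N+]=[N-])C(=O)OC
F4 | step 4 | racemic dimethyl cis-2-methyl-3-[4-(pivaloyloxy)phenyl]cyclopropane-1,1-dicarboxylate (both enantiomers) | COC(=O)C1(C(=O)OC)[C@H](C)[C@@H]1c1ccc(OC(=O)C(C)(C)C)cc1.COC(=O)C1(C(=O)OC)[C@@H](C)[C@H]1c1ccc(OC(=O)C(C)(C)C)cc1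
F5 | step 12 | 2-{4-(benzyloxy)-3-[(2R)-1-(4-(benzyloxy)phenyl)propan-2-yl]phenyl}-5-(4-hydroxyphenyl)-3-(methoxycarbonyl)-4-methyltetrahydrofuran-3-carboxylic acid (2,5-cis, 4,5-trans, C3 not defined) | COC(=O)C1(C(=O)O)[C@H](C)[C@@H](c2ccc(O)cc2)O[C@H]1c1ccc(OCc2ccccc2)c([C@H](C)Cc2ccc(OCc3ccccc3)cc2)c1
F6 | step 12 | methyl 2-{4-(benzyloxy)-3-[(2R)-1-(4-(benzyloxy)phenyl)propan-2-yl]phenyl}-5-(4-hydroxyphenyl)-4-methyltetrahydrofuran-3-carboxylate (C3 epimers) | COC(=O)C1[C@H](C)[C@@H](c2ccc(O)cc2)O[C@H]1c1ccc(OCc2ccccc2)c([C@H](C)Cc2ccc(OCc3ccccc3)cc2)c1
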